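**Retrosynthetic overview**
1. Target 26, read as epioritin-(4β→6)-oritin-4α-ol, comes from NaBH4 reduction of the lower C4 ketone of 25, which comes from hydrogenolysis of heptabenzyl ether 24; the ketone keeps the lower unit from ionising at its own C4 until the last step.
2. 24 comes from carbinol 23 (both C4 epimers) by ionisation at C4 and Friedel–Crafts closure of the upper pyran ring (O1–C2–C3–C4–C4a–C8a) through the C4–C4a bond. The enabling feature: the interflavan carbon C4 is benzylic to C6 of lower ring A and flanked by O7 (ortho) and O1 (para), so it ionises easily, and C4a is the only free carbon ortho to O1 on upper ring A and lies para to the O7 ether.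
3. 23 comes from aldehyde 22 (upper C2, C3, ring A and ring B) and lower aryl iodide 9 by a Nozaki–Hiyama–Kishi union at C4–C6; no stereocontrol is needed there.
4. 22 comes from (R)-glyceraldehyde acetonide 14 by anti aryl Grignard addition and Mitsunobu etherification with phenol 12 (inversion sets C2); 9 comes from gallacetophenone 1 via chalcone 6, Juliá–Colonna epoxidation and acid cyclisation.
5. Ring order: lower pyranone ring (step 6), then upper pyran ring (step 16); all benzene rings are bought.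

Key step: step 16

Remark: flavan numbering is used throughout; the upper unit is the C4-linked one (2R,3R,4S, 2,3-cis-3,4-trans), the lower unit is the C6-linked flavan-3,4-diol (2R,3S,4R, all-trans); compounds 1, 5, 10, 13 and 14 are taken as purchased.

**Route**

Step 1
Reactants: 1 2,3,4-trihydroxyacetophenone
Product: 2 1-[3,4-bis(benzyloxy)-2-hydroxyphenyl]ethan-1-one
Conditions: BnBr (2.1 equiv), K2CO3, acetone, reflux
Reagents that add atoms: benzyl bromide, BrCc1ccccc1
Why: Williamson etherification should alkylate the 3- and 4-hydroxyls while the 2-hydroxyl, held in a hydrogen bond to the acetyl carbonyl, stays free.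

Step 2
Reactants: 2 1-[3,4-bis(benzyloxy)-2-hydroxyphenyl]ethan-1-one
Product: 3 1-[3,4-bis(benzyloxy)-2-hydroxy-5-iodophenyl]ethan-1-one
Conditions: NIS, TFA (cat.), MeCN, 0 °C → rt
Reagents that add atoms: N-iodosuccinimide, O=C1CCC(=O)N1I
Why: Electrophilic aromatic iodination should go para to the free phenol and ortho to the 4-benzyloxy group, the only doubly activated open position, which becomes C6 of the lower unit.

Step 3
Reactants: 3 1-[3,4-bis(benzyloxy)-2-hydroxy-5-iodophenyl]ethan-1-one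
Product: 4 1-[3,4-bis(benzyloxy)-5-iodo-2-(methoxymethoxy)phenyl]ethan-1-one
Conditions: NaH, MOMCl, DMF, 0 °C
Reagents that add atoms: chloromethyl methyl ether, COCCl
Why: O-Alkylation of the phenoxide as its methoxymethyl ether masks the phenol so that the basic condensation and epoxidation steps cannot divert into Algar–Flynn–Oyamada-type cyclisations.

Step 4
Reactants: 4 1-[3,4-bis(benzyloxy)-5-iodo-2-(methoxymethoxy)phenyl]ethan-1-one; 5 4-(benzyloxy)benzaldehyde
Product: 6 (E)-3-[4-(benzyloxy)phenyl]-1-[3,4-bis(benzyloxy)-5-iodo-2-(methoxymethoxy)phenyl]prop-2-en-1-one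
Conditions: KOH (aq), EtOH/THF, rt
Reagents that add atoms: none
Why: Claisen–Schmidt condensation of the methyl ketone with the non-enolisable aldehyde should give the (E)-chalcone under thermodynamic control.

Step 5
Reactants: 6 (E)-3-[4-(benzyloxy)phenyl]-1-[3,4-bis(benzyloxy)-5-iodo-2-(methoxymethoxy)phenyl]prop-2-en-1-one
Product: 7 [(2R,3S)-3-[4-(benzyloxy)phenyl]oxiran-2-yl][3,4-bis(benzyloxy)-5-iodo-2-(methoxymethoxy)phenyl]methanone
Conditions: urea–H2O2, DBU, poly-L-leucine, THF, rt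
Reagents that add atoms: hydrogen peroxide (used as its urea adduct), OO
Why: Juliá–Colonna epoxidation within the helical poly-L-leucine should deliver the (αR,βS)-trans-epoxide, which fixes the future C3 of the lower unit and, after inversion, its C2.

Step 6
Reactants: 7 [(2R,3S)-3-[4-(benzyloxy)phenyl]oxiran-2-yl][3,4-bis(benzyloxy)-5-iodo-2-(methoxymethoxy)phenyl]methanone
Product: 9 (2R,3R)-7,8-bis(benzyloxy)-2-[4-(benzyloxy)phenyl]-3-hydroxy-6-iodo-2,3-dihydro-4H-chromen-4-one, via 2'-hydroxy epoxyketone 8 (not isolated)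
Conditions: HCl (1 M), MeOH/THF, 50 °C
Reagents that add atoms: none
Why: Acid cleaves the methoxymethyl ether and the freed phenol opens the epoxide at the benzylic carbon (6-endo epoxide opening, inversion, Cα–O bond untouched), which should give the trans-(2R,3R)-dihydroflavonol and closes the lower pyranone ring.

Step 7
Reactants: 10 2,3-bis(benzyloxy)benzaldehyde
Product: 12 2,3-bis(benzyloxy)phenol, via aryl formate 11 (not isolated)
Conditions: mCPBA, CH2Cl2, rt; then K2CO3 (cat.), MeOH, rt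
Reagents that add atoms: 3-chloroperoxybenzoic acid, OOC(=O)c1cccc(Cl)c1
Why: In this Dakin-type Baeyer–Villiger oxidation the electron-rich aryl group should migrate to give the formate, which is methanolysed to the phenol.

Step 8
Reactants: 13 1-(benzyloxy)-4-bromobenzene; 14 (R)-2,2-dimethyl-1,3-dioxolane-4-carbaldehyde
Product: 16 (S)-[4-(benzyloxy)phenyl][(4R)-2,2-dimethyl-1,3-dioxolan-4-yl]methanol, via arylmagnesium bromide 15 (not isolated)
Conditions: Mg, THF, 40 °C; then 14, THF, −78 °C; NH4Cl (aq)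
Reagents that add atoms: none
Why: Grignard addition to the α-alkoxy aldehyde under Felkin–Anh control should favour the anti (1S) carbinol, and the minor syn epimer is removed by chromatography.

Step 9
Reactants: 16 (S)-[4-(benzyloxy)phenyl][(4R)-2,2-dimethyl-1,3-dioxolan-4-yl]methanol; 12 2,3-bis(benzyloxy)phenol
Product: 17 (4R)-4-[(R)-[2,3-bis(benzyloxy)phenoxy][4-(benzyloxy)phenyl]methyl]-2,2-dimethyl-1,3-dioxolane
Conditions: PPh3, DIAD, toluene, 0 °C → rt
Reagents that add atoms: none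
Why: In the Mitsunobu etherification the phenol displaces the activated benzylic hydroxyl with inversion, which sets the (R) configuration of the future C2 in the threo relation to the adjacent oxygen that becomes the 2,3-cis relation of the upper unit.

Step 10
Reactants: 17 (4R)-4-[(R)-[2,3-bis(benzyloxy)phenoxy][4-(benzyloxy)phenyl]methyl]-2,2-dimethyl-1,3-dioxolane
Product: 18 (2R,3R)-3-[2,3-bis(benzyloxy)phenoxy]-3-[4-(benzyloxy)phenyl]propane-1,2-diol
Conditions: AcOH/H2O/THF (4:1:1), 45 °C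
Reagents that add atoms: none
Why: Mild acetal hydrolysis frees the diol under conditions that the benzylic aryl ether is expected to survive.

Step 11
Reactants: 18 (2R,3R)-3-[2,3-bis(benzyloxy)phenoxy]-3-[4-(benzyloxy)phenyl]propane-1,2-diol
Product: 19 (2R,3R)-3-[2,3-bis(benzyloxy)phenoxy]-3-[4-(benzyloxy)phenyl]-1-[(tert-butyldiphenylsilyl)oxy]propan-2-ol
Conditions: TBDPSCl, imidazole, CH2Cl2, 0 °C
Reagents that add atoms: tert-butyl(chloro)diphenylsilane, CC(C)(C)[Si](Cl)(c1ccccc1)c1ccccc1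
Why: Silyl ether formation should be selective for the primary hydroxyl on steric grounds.

Step 12
Reactants: 19 (2R,3R)-3-[2,3-bis(benzyloxy)phenoxy]-3-[4-(benzyloxy)phenyl]-1-[(tert-butyldiphenylsilyl)oxy]propan-2-ol
Product: 20 [(2R,3R)-2-(benzyloxy)-3-[2,3-bis(benzyloxy)phenoxy]-3-[4-(benzyloxy)phenyl]propoxy](tert-butyl)diphenylsilane
Conditions: NaH, BnBr, Bu4NI (cat.), THF, 0 °C → rt
Reagents that add atoms: benzyl bromide, BrCc1ccccc1
Why: Williamson benzylation of the secondary alkoxide puts the ether on the future O3, and the bulky silyl group should be slow to migrate.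

Step 13
Reactants: 20 [(2R,3R)-2-(benzyloxy)-3-[2,3-bis(benzyloxy)phenoxy]-3-[4-(benzyloxy)phenyl]propoxy](tert-butyl)diphenylsilane
Product: 21 (2R,3R)-2-(benzyloxy)-3-[2,3-bis(benzyloxy)phenoxy]-3-[4-(benzyloxy)phenyl]propan-1-ol
Conditions: TBAF, AcOH, THF, rt
Reagents that add atoms: none
Why: Fluoride-mediated desilylation frees the primary alcohol, with acetic acid buffering the alkoxide.

Step 14
Reactants: 21 (2R,3R)-2-(benzyloxy)-3-[2,3-bis(benzyloxy)phenoxy]-3-[4-(benzyloxy)phenyl]propan-1-ol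
Product: 22 (2S,3R)-2-(benzyloxy)-3-[2,3-bis(benzyloxy)phenoxy]-3-[4-(benzyloxy)phenyl]propanal
Conditions: Dess–Martin periodinane, NaHCO3, CH2Cl2, 0 °C → rt; used crude
Reagents that add atoms: none
Why: Dess–Martin oxidation under buffered, non-basic conditions should give the α-benzyloxy aldehyde without epimerisation or β-elimination of the aryloxy group.

Step 15
Reactants: 22 (2S,3R)-2-(benzyloxy)-3-[2,3-bis(benzyloxy)phenoxy]-3-[4-(benzyloxy)phenyl]propanal; 9 (2R,3R)-7,8-bis(benzyloxy)-2-[4-(benzyloxy)phenyl]-3-hydroxy-6-iodo-2,3-dihydro-4H-chromen-4-one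
Product: 23 (2R,3R)-7,8-bis(benzyloxy)-6-[(1RS,2R,3R)-2-(benzyloxy)-3-[2,3-bis(benzyloxy)phenoxy]-3-[4-(benzyloxy)phenyl]-1-hydroxypropyl]-2-[4-(benzyloxy)phenyl]-3-hydroxy-2,3-dihydro-4H-chromen-4-one (both epimers at the carbinol carbon)
Conditions: CrCl2 (6 equiv), NiCl2 (5 mol %), DMF, rt
Reagents that add atoms: none
Why: In the Nozaki–Hiyama–Kishi coupling zerovalent nickel inserts into the aryl iodide and the aryl group passes to chromium, which adds only to the aldehyde while the ketone and free hydroxyl of 9 are tolerated; no facial control is needed because both carbinol epimers converge in step 16.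

Step 16
Reactants: 23 (2R,3R)-7,8-bis(benzyloxy)-6-[(1RS,2R,3R)-2-(benzyloxy)-3-[2,3-bis(benzyloxy)phenoxy]-3-[4-(benzyloxy)phenyl]-1-hydroxypropyl]-2-[4-(benzyloxy)phenyl]-3-hydroxy-2,3-dihydro-4H-chromen-4-one (both epimers)
Product: 24 (2R,3R)-7,8-bis(benzyloxy)-2-[4-(benzyloxy)phenyl]-3-hydroxy-6-[(2R,3R,4R)-3,7,8-tris(benzyloxy)-2-[4-(benzyloxy)phenyl]-3,4-dihydro-2H-chromen-4-yl]-2,3-dihydro-4H-chromen-4-one (upper unit 2,3-cis-3,4-trans)
Conditions: Bi(OTf)3 (10 mol %), CH2Cl2 (5 mM), −20 → 0 °C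
Reagents that add atoms: none
Why: Bi(OTf)3 ionises the carbinol of either C4 epimer of 23 to one and the same benzylic cation, stabilised by O7 (ortho) and O1 (para) of lower ring A, and the tethered upper ring A captures it through C4a, an intramolecular Friedel–Crafts alkylation with a benzylic alcohol of the kind used to make 4-arylchromans. The pyran ring closes by a 6-exo-trig attack on the cationic carbon (the C4=C6 π-character of the cation stays outside the new ring), forming the C4–C4a bond. C4 is the one new stereocentre and is controlled by C3: allylic 1,3-strain against the ortho positions of lower ring A holds the C3–H bond in the plane of the cation, C4a can reach C4 only from the face that carries C2, and so it bonds anti to the C3–OBn bond, giving the 3,4-trans (4β-aryl) isomer, the same sense as in diastereoselective trapping of benzylic cations that bear an α-stereocentre. Because the stereocentre at C4 is erased on ionisation, the unselective union of step 15 is funnelled into a single configuration. The step needs chemoselective ionisation at C4 and regioselective C-alkylation: the free hydroxyl is the best Lewis base and leaving group in 23, the C4 ketone keeps the lower unit from forming a cation at its own C4, and the C2–O aryl ether should survive catalytic acid at low temperature, while C4a is the only unsubstituted carbon ortho to O1 and is para to the 7-benzyloxy group.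

Step 17
Reactants: 24 (2R,3R)-7,8-bis(benzyloxy)-2-[4-(benzyloxy)phenyl]-3-hydroxy-6-[(2R,3R,4R)-3,7,8-tris(benzyloxy)-2-[4-(benzyloxy)phenyl]-3,4-dihydro-2H-chromen-4-yl]-2,3-dihydro-4H-chromen-4-one
Product: 25 (2R,3R)-3,7,8-trihydroxy-2-(4-hydroxyphenyl)-6-[(2R,3R,4S)-3,7,8-trihydroxy-2-(4-hydroxyphenyl)-3,4-dihydro-2H-chromen-4-yl]-2,3-dihydro-4H-chromen-4-one
Conditions: H2 (1 atm), 10% Pd/C, THF/MeOH, rt
Reagents that add atoms: none
Why: Hydrogenolysis should remove all seven benzyl ethers while the conjugated chromanone carbonyl and the two cyclic benzylic O1–C2 bonds survive at one atmosphere.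

Step 18
Reactants: 25 (2R,3R)-3,7,8-trihydroxy-2-(4-hydroxyphenyl)-6-[(2R,3R,4S)-3,7,8-trihydroxy-2-(4-hydroxyphenyl)-3,4-dihydro-2H-chromen-4-yl]-2,3-dihydro-4H-chromen-4-one
Product: 26 (2R,3S,4R)-2-(4-hydroxyphenyl)-6-[(2R,3R,4S)-3,7,8-trihydroxy-2-(4-hydroxyphenyl)-3,4-dihydro-2H-chromen-4-yl]-3,4-dihydro-2H-chromene-3,4,7,8-tetrol (CNP0391561.5)
Conditions: NaBH4 (excess), degassed EtOH, argon, 0 °C → rt; AcOH to pH 6; Sephadex LH-20
Reagents that add atoms: none
Why: In this NaBH4 ketone reduction axial hydride delivery to the 2,3-trans-3-hydroxychromanone should give the equatorial 4-hydroxyl trans to O3 (4R, the 4α-ol), the sense established for trans-dihydroflavonols.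

**Compound list**
1 | 2,3,4-trihydroxyacetophenone | CC(=O)c1ccc(O)c(O)c1O | starting material
2 | 1-[3,4-bis(benzyloxy)-2-hydroxyphenyl]ethan-1-one | CC(=O)c1ccc(OCc2ccccc2)c(OCc2ccccc2)c1O | intermediate
3 | 1-[3,4-bis(benzyloxy)-2-hydroxy-5-iodophenyl]ethan-1-one | CC(=O)c1cc(I)c(OCc2ccccc2)c(OCc2ccccc2)c1O | intermediate
4 | 1-[3,4-bis(benzyloxy)-5-iodo-2-(methoxymethoxy)phenyl]ethan-1-one | CC(=O)c1cc(I)c(OCc2ccccc2)c(OCc2ccccc2)c1OCOC | intermediate
5 | 4-(benzyloxy)benzaldehyde | O=Cc1ccc(OCc2ccccc2)cc1 | starting material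
6 | (E)-3-[4-(benzyloxy)phenyl]-1-[3,4-bis(benzyloxy)-5-iodo-2-(methoxymethoxy)phenyl]prop-2-en-1-one | O=C(/C=C/c1ccc(OCc2ccccc2)cc1)c1cc(I)c(OCc2ccccc2)c(OCc2ccccc2)c1OCOC | intermediate
7 | [(2R,3S)-3-[4-(benzyloxy)phenyl]oxiran-2-yl][3,4-bis(benzyloxy)-5-iodo-2-(methoxymethoxy)phenyl]methanone | O=C([C@@H]1O[C@H]1c1ccc(OCc2ccccc2)cc1)c1cc(I)c(OCc2ccccc2)c(OCc2ccccc2)c1OCOC | intermediate
8 | [(2R,3S)-3-[4-(benzyloxy)phenyl]oxiran-2-yl][3,4-bis(benzyloxy)-2-hydroxy-5-iodophenyl]methanone | O=C([C@@H]1O[C@H]1c1ccc(OCc2ccccc2)cc1)c1cc(I)c(OCc2ccccc2)c(OCc2ccccc2)c1O | intermediate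
9 | (2R,3R)-7,8-bis(benzyloxy)-2-[4-(benzyloxy)phenyl]-3-hydroxy-6-iodo-2,3-dihydro-4H-chromen-4-one | Ic1cc2c(c(OCc3ccccc3)c1OCc1ccccc1)O[C@H](c1ccc(OCc3ccccc3)cc1)[C@@H](O)C2=O | intermediate
10 | 2,3-bis(benzyloxy)benzaldehyde | O=Cc1cccc(OCc2ccccc2)c1OCc1ccccc1 | starting material
11 | 2,3-bis(benzyloxy)phenyl formate | O=COc1cccc(OCc2ccccc2)c1OCc1ccccc1 | intermediate
12 | 2,3-bis(benzyloxy)phenol | Oc1cccc(OCc2ccccc2)c1OCc1ccccc1 | intermediate
13 | 1-(benzyloxy)-4-bromobenzene | Brc1ccc(OCc2ccccc2)cc1 | starting material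
14 | (R)-2,2-dimethyl-1,3-dioxolane-4-carbaldehyde | O=C[C@H]1COC(C)(C)O1 | starting material
15 | [4-(benzyloxy)phenyl]magnesium bromide | Br[Mg]c1ccc(OCc2ccccc2)cc1 | intermediate
16 | (S)-[4-(benzyloxy)phenyl][(4R)-2,2-dimethyl-1,3-dioxolan-4-yl]methanol | O[C@@H](c1ccc(OCc2ccccc2)cc1)[C@H]1COC(C)(C)O1 | intermediate
17 | (4R)-4-[(R)-[2,3-bis(benzyloxy)phenoxy][4-(benzyloxy)phenyl]methyl]-2,2-dimethyl-1,3-dioxolane | C(c1ccccc1)Oc1cccc(O[C@H](c2ccc(OCc3ccccc3)cc2)[C@H]2COC(C)(C)O2)c1OCc1ccccc1 | intermediate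
18 | (2R,3R)-3-[2,3-bis(benzyloxy)phenoxy]-3-[4-(benzyloxy)phenyl]propane-1,2-diol | C(c1ccccc1)Oc1cccc(O[C@H](c2ccc(OCc3ccccc3)cc2)[C@H](O)CO)c1OCc1ccccc1 | intermediate
19 | (2R,3R)-3-[2,3-bis(benzyloxy)phenoxy]-3-[4-(benzyloxy)phenyl]-1-[(tert-butyldiphenylsilyl)oxy]propan-2-ol | C(c1ccccc1)Oc1cccc(O[C@H](c2ccc(OCc3ccccc3)cc2)[C@H](O)CO[Si](c2ccccc2)(c2ccccc2)C(C)(C)C)c1OCc1ccccc1 | intermediate
20 | [(2R,3R)-2-(benzyloxy)-3-[2,3-bis(benzyloxy)phenoxy]-3-[4-(benzyloxy)phenyl]propoxy](tert-butyl)diphenylsilane | C(c1ccccc1)Oc1cccc(O[C@H](c2ccc(OCc3ccccc3)cc2)[C@H](OCc2ccccc2)CO[Si](c2ccccc2)(c2ccccc2)C(C)(C)C)c1OCc1ccccc1 | intermediate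
21 | (2R,3R)-2-(benzyloxy)-3-[2,3-bis(benzyloxy)phenoxy]-3-[4-(benzyloxy)phenyl]propan-1-ol | C(c1ccccc1)Oc1cccc(O[C@H](c2ccc(OCc3ccccc3)cc2)[C@H](OCc2ccccc2)CO)c1OCc1ccccc1 | intermediate
22 | (2S,3R)-2-(benzyloxy)-3-[2,3-bis(benzyloxy)phenoxy]-3-[4-(benzyloxy)phenyl]propanal | C(c1ccccc1)Oc1cccc(O[C@H](c2ccc(OCc3ccccc3)cc2)[C@H](OCc2ccccc2)C=O)c1OCc1ccccc1 | intermediate
23 | (2R,3R)-7,8-bis(benzyloxy)-6-[(1RS,2R,3R)-2-(benzyloxy)-3-[2,3-bis(benzyloxy)phenoxy]-3-[4-(benzyloxy)phenyl]-1-hydroxypropyl]-2-[4-(benzyloxy)phenyl]-3-hydroxy-2,3-dihydro-4H-chromen-4-one (both epimers at the carbinol carbon) | OC(c1cc2c(c(OCc3ccccc3)c1OCc1ccccc1)O[C@H](c1ccc(OCc3ccccc3)cc1)[C@@H](O)C2=O)[C@@H](OCc1ccccc1)[C@H](Oc1cccc(OCc2ccccc2)c1OCc1ccccc1)c1ccc(OCc2ccccc2)cc1 | intermediate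
24 | (2R,3R)-7,8-bis(benzyloxy)-2-[4-(benzyloxy)phenyl]-3-hydroxy-6-[(2R,3R,4R)-3,7,8-tris(benzyloxy)-2-[4-(benzyloxy)phenyl]-3,4-dihydro-2H-chromen-4-yl]-2,3-dihydro-4H-chromen-4-one (upper unit 2,3-cis-3,4-trans) | C(c1ccccc1)Oc1ccc([C@H]2Oc3c(ccc(OCc4ccccc4)c3OCc3ccccc3)[C@H](c3cc4c(c(OCc5ccccc5)c3OCc3ccccc3)O[C@H](c3ccc(OCc5ccccc5)cc3)[C@@H](O)C4=O)[C@H]2OCc2ccccc2)cc1 | intermediate
25 | (2R,3R)-3,7,8-trihydroxy-2-(4-hydroxyphenyl)-6-[(2R,3R,4S)-3,7,8-trihydroxy-2-(4-hydroxyphenyl)-3,4-dihydro-2H-chromen-4-yl]-2,3-dihydro-4H-chromen-4-one | Oc1ccc([C@H]2Oc3c(ccc(O)c3O)[C@H](c3cc4c(c(O)c3O)O[C@H](c3ccc(O)cc3)[C@@H](O)C4=O)[C@H]2O)cc1 | intermediate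
26 | (2R,3S,4R)-2-(4-hydroxyphenyl)-6-[(2R,3R,4S)-3,7,8-trihydroxy-2-(4-hydroxyphenyl)-3,4-dihydro-2H-chromen-4-yl]-3,4-dihydro-2H-chromene-3,4,7,8-tetrol (CNP0391561.5) | Oc1ccc([C@H]2Oc3c(ccc(O)c3O)[C@H](c3cc4c(c(O)c3O)O[C@H](c3ccc(O)cc3)[C@@H](O)[C@@H]4O)[C@H]2O)cc1 | target

**Totals**
Total step count: 18.
Longest linear sequence: 11 steps (13 and 14 to 26, steps 8–18); the lower-unit branch is 10 steps (1 to 26 through steps 1–6 and 15–18).

**Steps most likely to fail**

Step 16. What may go wrong: heterolysis of the C2–O bond (a 4-benzyloxybenzyl aryl ether) competing with ionisation at C4; a 1,2-hydride shift or proton loss from the cation before ring closure; erosion of facial selectivity at C4. The fallback sets out from 23 and comes back at 24. It separates activation from ionisation so that no acid is present. Carbinol 23 is acylated with trifluoroacetic anhydride and 2,6-lutidine (CH2Cl2, −40 °C) to the bis(trifluoroacetate) F1. F1 is then dissolved in hexafluoroisopropanol/CH2Cl2 containing 2,6-lutidine at 0 °C, where only the doubly oxygen-stabilised benzylic ester at C4 should solvolyse to the same cation and close onto C4a (solvolytic Friedel–Crafts alkylation). Work-up with NaHCO3 in MeOH should cleave the trifluoroacetate left on O3 of the lower unit and give 24.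

Step 15. What may go wrong: slow oxidative addition and transmetallation of the electron-rich, ortho-substituted aryl iodide, with proto-deiodination of 9 and loss of the aldehyde by β-elimination of the aryloxy group or pinacol coupling. The fallback sets out from 9 and comes back at 23. It replaces chromium by boron and rhodium. Miyaura borylation of 9 (Pd(dppf)Cl2, bis(pinacolato)diboron, KOAc, dioxane, 80 °C) should give the pinacol boronate F2. Rhodium-catalysed 1,2-addition of F2 to aldehyde 22 ([Rh(cod)OH]2, dioxane/H2O, 40 °C), a reaction that leaves ketones untouched, should then give 23 as the same epimer mixture.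

Step 9. What may go wrong: ionisation of the activated 4-benzyloxybenzylic oxyphosphonium intermediate, which would cost stereochemical fidelity at the future C2, or no substitution at the hindered carbinol. The fallback sets out from 16 and comes back at 17. It forms the ether with retention at carbon instead of inversion. Dess–Martin oxidation of 16 should give the aryl ketone F3. Felkin–Anh reduction with LiBH(s-Bu)3 (THF, −78 °C) should give the syn (R)-carbinol F4. Ullmann-type O-arylation of F4 with 1,2-bis(benzyloxy)-3-iodobenzene (Ic1cccc(OCc2ccccc2)c1OCc1ccccc1; CuI, 3,4,7,8-tetramethyl-1,10-phenanthroline, Cs2CO3, toluene, 110 °C) forms the C–O bond at the arene carbon, so the carbinol configuration is kept and 17 results.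

**Further compounds**
F1 | step 16 | bis(trifluoroacetate) of 23 (esters at the C4 carbinol oxygen and at O3 of the lower unit; both C4 epimers) | FC(F)(F)C(=O)OC(c1cc2c(c(OCc3ccccc3)c1OCc1ccccc1)O[C@H](c1ccc(OCc3ccccc3)cc1)[C@@H](OC(=O)C(F)(F)F)C2=O)[C@@H](OCc1ccccc1)[C@H](Oc1cccc(OCc2ccccc2)c1OCc1ccccc1)c1ccc(OCc2ccccc2)cc1
F2 | step 15 | (2R,3R)-7,8-bis(benzyloxy)-2-[4-(benzyloxy)phenyl]-3-hydroxy-6-(4,4,5,5-tetramethyl-1,3,2-dioxaborolan-2-yl)-2,3-dihydro-4H-chromen-4-one | CC1(C)OB(OC1(C)C)c1cc2c(c(OCc3ccccc3)c1OCc1ccccc1)O[C@H](c1ccc(OCc3ccccc3)cc1)[C@@H](O)C2=O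
F3 | step 9 | [4-(benzyloxy)phenyl][(4R)-2,2-dimethyl-1,3-dioxolan-4-yl]methanone | O=C(c1ccc(OCc2ccccc2)cc1)[C@H]1COC(C)(C)O1
F4 | step 9 | (R)-[4-(benzyloxy)phenyl][(4R)-2,2-dimethyl-1,3-dioxolan-4-yl]methanol | O[C@H](c1ccc(OCc2ccccc2)cc1)[C@H]1COC(C)(C)O1
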